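The teal run, made earlier with twice the protic impurity of the blue flask and otherwise the same charge, has been followed far past the last blue reading. At 8.00 min the two stand level in starting material, 40.4% in blue against 40.2% in teal.

| flask | starting material | second substrate | partner | protic impurity | capture agent | precatalyst | remark | time |
|---|---|---|---|---|---|---|---|---|
| blue | 0.013 M (fed, over 20 min) | 0.50 equiv | 1.2 equiv | 0.26 mM | 1.3 mM | 1 mol% | the very flask that is asked about, followed so far |  |
| teal | 0.013 M (fed, over 20 min) | 0.50 equiv | 1.2 equiv | 0.52 mM | 1.3 mM | 1 mol% | run made earlier |  |
| flask | 0.013 M (fed, over 20 min) | 0.500 equiv | 1.20 equiv | 0.260 mM | 1.30 mM | 1 mol% |  | 1.0 h |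

| run | time / min | starting material / % | target / % |
|---|---|---|---|
| blue | 0.500 | 2.0 | 0.3 |
| blue | 1.33 | 7.2 | 0 |
| blue | 3.00 | 14.9 | 0 |
| blue | 8.00 | 40.4 | 1.2 |
| teal | 8.00 | 40.2 | 0 |
| teal | 20.0 | 100.2 | 0.2 |
| teal | 40.0 | 99.3 | 0.7 |
| teal | 60.0 | 98.5 | 1.4 |

(readings scatter by 0.5 percentage points)

* amount of starting material in percent of the starting material charged, at 6.0 min, 20 min and 1.0 h

- the numbers in the tables scatter with a standard deviation of 0.5 percentage points
- steps thought possible: starting material + free catalyst <-> catalyst intermediate A; partner + catalyst intermediate A -> free catalyst + target; second substrate + free catalyst <-> catalyst intermediate B; partner + catalyst intermediate B -> free catalyst + second product; partner + precatalyst -> free catalyst + spent reagent; partner + protic impurity -> quenched reagent; catalyst intermediate B + capture agent -> trapped intermediate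
- percentages count the whole charge, also what has not yet gone in

I keep a ledger of the starting material in shares of the whole charge, with a line for what has not yet gone in, one for what sits free, one for what is on the catalyst and one for target. The catalyst line is small, since the precatalyst is 1 mol% of the charge. In teal at 60.0 min the free and target lines add up to 99.9%, a gap of 0.1 percentage points against a scatter of 0.5 points. So I leave the catalyst line empty and let free starting material and target close the books.

The feed brings in 0.0500 min⁻¹ of the charge. After the feed, teal's target climbs from 0.2% to 1.4% over the next 40.0 min, nearly steadily: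

leak = 0.0180 h⁻¹

This leak, the share of the charge that passes into target per hour once the feed is over, is read off two scattered teal readings, and I book it as a zero-order rate. I freeze it and carry it to blue.

At 6.0 min: feed × time = 30.0%, with no target booked.

At 20 min: whole charge less teal's target = 99.8%.

At 1.0 h: 99.8% − leak × 40.0 min = 98.6%.

The forecast gives 29.8%, 99.3% and 97.5%. Reading a hint in blue's target, it chose to “shade the values a little lower”, so its last entry stands below mine by 1.1 points.

The blue flask gives 30.0%, 99.8% and 98.8%, and the forecast holds within its margin.

starting material + free catalyst ⇌ catalyst intermediate A (K = 48.0 M⁻¹, k = 170 M⁻¹ min⁻¹); partner + catalyst intermediate A → free catalyst + target (k = 27.0 M⁻¹ min⁻¹); second substrate + free catalyst ⇌ catalyst intermediate B (K = 410 M⁻¹, k = 110 M⁻¹ min⁻¹); partner + catalyst intermediate B → free catalyst + second product (k = 30.0 M⁻¹ min⁻¹); partner + precatalyst → free catalyst + spent reagent (k = 0.890 M⁻¹ min⁻¹); partner + protic impurity → quenched reagent (k = 43.0 M⁻¹ min⁻¹); catalyst intermediate B + capture agent → trapped intermediate (k = 42.0 M⁻¹ min⁻¹) Its protic impurity is gone, 0% of the charge left at 1.00 h, yet leaving out that step with the partner makes no difference to these figures. Frozen at 0.0180 h⁻¹ and started from the blue flask's 1.13% of target at 1.00 h, the leak books 2.93% by 2.00 h, and the blue flask stands at 2.60%.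

The numbers in the tables are calculated for substances that don't exist; scatter was added.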